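## Retrosynthetic overview

1. Target 22 ⇐ depsidone dimethyl ether 21 by cleavage of the two aryl methyl ethers (ring A O-methyl next to the formyl group, ring B O8-methyl).
2. Ring C (seven-membered) ⇐ fluoro depside 20. In ring A the carbon bonded to the ether oxygen of ring C lies between the formyl-bearing carbon and the carbon bearing the lactone carbonyl, so a C–F bond at that carbon is activated by two ortho carbonyl groups toward the ring B O7 phenoxide, which the O6 ester holds beside it.
3. 20 ⇐ ring A acid 9 + chromanone phenol 17 (O7 masked as its 4-methoxybenzyl ether), then removal of that ether.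
4. Ring A acid 9 ⇐ 3-fluoro-5-methylphenol 1: O-methylation, para-bromination, lithiation/formylation between F and OMe, Br/Li exchange and CO2.
5. Rings B/D chromanone 17 ⇐ quinone 10: reduction, C-acetylation, Kabbe annulation, O6-directed 7-O-demethylation, 7-O-alkylation. Ring order: A and B are bought as arenes, ring D closes in step 8, ring C in step 13.

Key step: step 13

Remark on the chemistry: ring A is the formyl-bearing benzoate ring, ring B the benzo ring of the chromanone, ring C the dioxepinone, ring D the dihydropyranone; ring B/D positions use chromanone numbering (O1, C2, C3, C4=O, C4a, C5–C8, C8a); methyl ethers are carried on the ring A phenol and on O8 because the O8 methyl comes with the quinone and methyl ethers tolerate the organolithium steps.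

## Route

Step 1
Reactants: 1 3-fluoro-5-methylphenol
Product: 2 1-fluoro-3-methoxy-5-methylbenzene
Conditions: MeI, K2CO3, acetone, reflux
Reagents that add atoms: iodomethane, CI
Why: Williamson O-methylation of the phenoxide should be clean, and the methyl ether tolerates the amide base and n-BuLi used in steps 3 and 5.

Step 2
Reactants: 2 1-fluoro-3-methoxy-5-methylbenzene
Product: 3 2-bromo-1-fluoro-5-methoxy-3-methylbenzene
Conditions: NBS, MeCN, 0 °C → rt
Reagents that add atoms: N-bromosuccinimide, O=C1CCC(=O)N1Br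
Why: Electrophilic aromatic bromination with NBS in acetonitrile is strongly para-directed by the methoxy group, so bromine should enter the carbon between F and CH3.

Step 3
Reactants: 3 2-bromo-1-fluoro-5-methoxy-3-methylbenzene
Product: 5 3-bromo-2-fluoro-6-methoxy-4-methylbenzaldehyde, via aryllithium 4 (not isolated)
Conditions: LiN(i-Pr)2 (LDA), THF, −78 °C; DMF, −78 °C; aq. HCl
Reagents that add atoms: N,N-dimethylformamide, CN(C)C=O
Why: Directed ortho-metalation removes the most acidic ring proton, the one flanked by F and OMe, with an amide base that does not exchange the bromide, and the aryllithium (kept at −78 °C to avoid loss of LiF) is formylated by DMF.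

Step 4
Reactants: 5 3-bromo-2-fluoro-6-methoxy-4-methylbenzaldehyde
Product: 6 2-(3-bromo-2-fluoro-6-methoxy-4-methylphenyl)-1,3-dioxolane
Conditions: ethylene glycol, p-TsOH (cat.), toluene, reflux, Dean–Stark
Reagents that add atoms: ethylene glycol, OCCO
Why: Acid-catalysed acetalization with azeotropic removal of water masks the aldehyde against n-BuLi in the next step.

Step 5
Reactants: 6 2-(3-bromo-2-fluoro-6-methoxy-4-methylphenyl)-1,3-dioxolane
Product: 9 2-fluoro-3-formyl-4-methoxy-6-methylbenzoic acid, via aryllithium 7 (not isolated), via lithium carboxylate 8 (not isolated)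
Conditions: n-BuLi, THF, −78 °C; CO2, −78 °C → rt; 2 M HCl, THF, rt
Reagents that add atoms: carbon dioxide, O=C=O; water, O
Why: Bromine–lithium exchange is fast at −78 °C and fixes the carboxylation site between F and CH3 without any question of regiochemistry, and the aqueous acid work-up hydrolyses the dioxolane back to the aldehyde.

Step 6
Reactants: 10 2,3-dimethoxy-5-methyl-1,4-benzoquinone
Product: 11 2,3-dimethoxy-5-methylbenzene-1,4-diol
Conditions: Na2S2O4, EtOAc/H2O, rt, under Ar
Reagents that add atoms: none
Why: Dithionite reduction of a benzoquinone to its hydroquinone is routine, and the air-sensitive product is used directly.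

Step 7
Reactants: 11 2,3-dimethoxy-5-methylbenzene-1,4-diol
Product: 12 1-(2,5-dihydroxy-3,4-dimethoxy-6-methylphenyl)ethan-1-one
Conditions: AcOH, BF3·OEt2, 90 °C; then aq. NaOAc
Reagents that add atoms: acetic acid, CC(=O)O
Why: Friedel–Crafts C-acetylation (direct or by O-acylation and Fries shift) can only occur at the single unsubstituted ring carbon, which is ortho to a hydroxyl and para to a methoxy group.

Step 8
Reactants: 12 1-(2,5-dihydroxy-3,4-dimethoxy-6-methylphenyl)ethan-1-one
Product: 14 6-hydroxy-7,8-dimethoxy-2,2,5-trimethylchroman-4-one, via enone 13 (not isolated)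
Conditions: acetone, pyrrolidine, toluene, reflux, under Ar
Reagents that add atoms: acetone, CC(C)=O
Why: Kabbe chromanone synthesis, in which amine-mediated aldol condensation with acetone gives the aryl 3-methylbut-2-enyl ketone and the only hydroxyl ortho to the acyl group closes ring D by 6-endo oxa-Michael addition; no stereocentre is formed.

Step 9
Reactants: 14 6-hydroxy-7,8-dimethoxy-2,2,5-trimethylchroman-4-one
Product: 16 6,7-dihydroxy-8-methoxy-2,2,5-trimethylchroman-4-one, via chloroboronate 15 (not isolated)
Conditions: BCl3 (2.2 equiv), CH2Cl2, −78 → 0 °C; then H2O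
Reagents that add atoms: none
Why: Neighbouring-hydroxyl-directed Lewis acid ether cleavage, in which the O6–BCl2 aryloxide chelates the adjacent 7-methoxy oxygen and chloride removes that methyl by SN2 to close a five-membered cyclic borate, O7 also being para to the C4 ketone and so the better leaving oxygen, while the 8-methoxy group and the vinylogous-ester oxygen O1 should survive at low temperature.

Step 10
Reactants: 16 6,7-dihydroxy-8-methoxy-2,2,5-trimethylchroman-4-one
Product: 17 6-hydroxy-8-methoxy-7-[(4-methoxybenzyl)oxy]-2,2,5-trimethylchroman-4-one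
Conditions: 4-methoxybenzyl chloride (1.05 equiv), K2CO3 (1.0 equiv), DMF, rt
Reagents that add atoms: 4-methoxybenzyl chloride, COc1ccc(CCl)cc1
Why: Williamson etherification under limiting base should take place at O7, because the 7-hydroxyl is para to the C4 ketone (a vinylogous acid) and ionizes before the 6-hydroxyl.

Step 11
Reactants: 9 2-fluoro-3-formyl-4-methoxy-6-methylbenzoic acid; 17 6-hydroxy-8-methoxy-7-[(4-methoxybenzyl)oxy]-2,2,5-trimethylchroman-4-one
Product: 19 8-methoxy-7-[(4-methoxybenzyl)oxy]-2,2,5-trimethyl-4-oxochroman-6-yl 2-fluoro-3-formyl-4-methoxy-6-methylbenzoate, via acid chloride 18 (not isolated)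
Conditions: (COCl)2, DMF (cat.), CH2Cl2, 0 °C → rt; then 17, Et3N, DMAP (cat.), CH2Cl2, 0 °C → rt
Reagents that add atoms: none
Why: Esterification through the acyl chloride with nucleophilic catalysis by DMAP joins the hindered acid to the only free phenol of 17, so the ester is placed on O6 without ambiguity.

Step 12
Reactants: 19 8-methoxy-7-[(4-methoxybenzyl)oxy]-2,2,5-trimethyl-4-oxochroman-6-yl 2-fluoro-3-formyl-4-methoxy-6-methylbenzoate
Product: 20 7-hydroxy-8-methoxy-2,2,5-trimethyl-4-oxochroman-6-yl 2-fluoro-3-formyl-4-methoxy-6-methylbenzoate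
Conditions: TFA, anisole, CH2Cl2, 0 °C
Reagents that add atoms: none
Why: Acidolysis of the 4-methoxybenzyl aryl ether, with anisole trapping the benzylic cation, frees O7 while the aryl ester, aldehyde, aryl fluoride and methyl ethers are inert to cold TFA.

Step 13
Reactants: 20 7-hydroxy-8-methoxy-2,2,5-trimethyl-4-oxochroman-6-yl 2-fluoro-3-formyl-4-methoxy-6-methylbenzoate
Product: 21 depsidone dimethyl ether (the target skeleton with OMe in place of both OH groups)
Conditions: Cs2CO3, DMF (0.01 M), 4 Å molecular sieves, rt → 50 °C, under Ar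
Reagents that add atoms: none
Why: Cs2CO3 ionizes the only free phenol, the ring B O7–H para to the C4 ketone, and the phenoxide adds to the fluorine-bearing ring A carbon, the charge of the Meisenheimer adduct being taken up by the ortho formyl and ortho ester carbonyl groups before fluoride is expelled. The closest known reaction type is the intramolecular SNAr diaryl ether formation used to close dibenzo-fused oxepinone and oxazepinone rings from ortho-fluoroaryl carbonyl compounds. Ring C closes as a seven-membered ring by addition–elimination (formally 7-exo-trig), and the ester tether brings the hindered phenoxide to a carbon that is flanked on both sides and would be hard to reach intermolecularly. No stereocentre is formed. The step needs the ester to stay on O6 while O7 attacks: a 1,2-acyl shift would have to pass through addition to a carbonyl flanked by F and CH3 and would produce the less stabilized O6 phenoxide, so the anion should reside on O7, and high dilution with exclusion of water should suppress intermolecular substitution and ester cleavage.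

Step 14
Reactants: 21 depsidone dimethyl ether
Product: 22 target depsidone (CNP0271978.0)
Conditions: BBr3 (5 equiv), CH2Cl2, −78 → 0 °C; then H2O
Reagents that add atoms: none
Why: Lewis acid O-demethylation should cleave both ethers, the ring A methoxy being activated by chelation to the ortho formyl group and the O8 methoxy being twisted out of conjugation between two oxygen substituents, while the hindered aryl lactone, the diaryl ether and the poorly basic vinylogous-ester oxygen O1 are expected to hold at or below 0 °C.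

## Compound list

1 | 3-fluoro-5-methylphenol | Cc1cc(O)cc(F)c1 | starting material
2 | 1-fluoro-3-methoxy-5-methylbenzene | COc1cc(C)cc(F)c1 | intermediate
3 | 2-bromo-1-fluoro-5-methoxy-3-methylbenzene | COc1cc(C)c(Br)c(F)c1 | intermediate
4 | (3-bromo-2-fluoro-6-methoxy-4-methylphenyl)lithium | COc1cc(C)c(Br)c(F)c1[Li] | intermediate
5 | 3-bromo-2-fluoro-6-methoxy-4-methylbenzaldehyde | COc1cc(C)c(Br)c(F)c1C=O | intermediate
6 | 2-(3-bromo-2-fluoro-6-methoxy-4-methylphenyl)-1,3-dioxolane | COc1cc(C)c(Br)c(F)c1C1OCCO1 | intermediate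
7 | [3-(1,3-dioxolan-2-yl)-2-fluoro-4-methoxy-6-methylphenyl]lithium | COc1cc(C)c([Li])c(F)c1C1OCCO1 | intermediate
8 | lithium 3-(1,3-dioxolan-2-yl)-2-fluoro-4-methoxy-6-methylbenzoate | COc1cc(C)c(C(=O)[O-])c(F)c1C1OCCO1.[Li+] | intermediate
9 | 2-fluoro-3-formyl-4-methoxy-6-methylbenzoic acid | COc1cc(C)c(C(=O)O)c(F)c1C=O | intermediate
10 | 2,3-dimethoxy-5-methyl-1,4-benzoquinone | COC1=C(OC)C(=O)C(C)=CC1=O | starting material
11 | 2,3-dimethoxy-5-methylbenzene-1,4-diol | COc1c(O)cc(C)c(O)c1OC | intermediate
12 | 1-(2,5-dihydroxy-3,4-dimethoxy-6-methylphenyl)ethan-1-one | CC(=O)c1c(C)c(O)c(OC)c(OC)c1O | intermediate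
13 | 1-(2,5-dihydroxy-3,4-dimethoxy-6-methylphenyl)-3-methylbut-2-en-1-one | CC(C)=CC(=O)c1c(C)c(O)c(OC)c(OC)c1O | intermediate
14 | 6-hydroxy-7,8-dimethoxy-2,2,5-trimethylchroman-4-one | COc1c(O)c(C)c2c(c1OC)OC(C)(C)CC2=O | intermediate
15 | cyclic B-chloro borate spanning O6 and O7 of 8-methoxy-2,2,5-trimethylchroman-4-one | COc1c2OB(Cl)Oc2c(C)c2c1OC(C)(C)CC2=O | intermediate
16 | 6,7-dihydroxy-8-methoxy-2,2,5-trimethylchroman-4-one | COc1c(O)c(O)c(C)c2c1OC(C)(C)CC2=O | intermediate
17 | 6-hydroxy-8-methoxy-7-[(4-methoxybenzyl)oxy]-2,2,5-trimethylchroman-4-one | COc1ccc(COc2c(O)c(C)c3c(c2OC)OC(C)(C)CC3=O)cc1 | intermediate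
18 | 2-fluoro-3-formyl-4-methoxy-6-methylbenzoyl chloride | COc1cc(C)c(C(=O)Cl)c(F)c1C=O | intermediate
19 | 8-methoxy-7-[(4-methoxybenzyl)oxy]-2,2,5-trimethyl-4-oxochroman-6-yl 2-fluoro-3-formyl-4-methoxy-6-methylbenzoate | COc1ccc(COc2c(OC(=O)c3c(C)cc(OC)c(C=O)c3F)c(C)c3c(c2OC)OC(C)(C)CC3=O)cc1 | intermediate
20 | 7-hydroxy-8-methoxy-2,2,5-trimethyl-4-oxochroman-6-yl 2-fluoro-3-formyl-4-methoxy-6-methylbenzoate | COc1cc(C)c(C(=O)Oc2c(C)c3c(c(OC)c2O)OC(C)(C)CC3=O)c(F)c1C=O | intermediate
21 | depsidone dimethyl ether (ring A O-methyl ortho to CHO, ring B O8-methyl) | Cc1cc(OC)c(C=O)c2c1C(=O)Oc1c(C)c3c(c(OC)c1O2)OC(C)(C)CC3=O | intermediate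
22 | target depsidone CNP0271978.0 | Cc1cc(O)c(C=O)c2c1C(=O)Oc1c(C)c3c(c(O)c1O2)OC(C)(C)CC3=O | target

## Step count

Total step count: 14. Longest linear sequence: 9 steps (steps 6–10, then 11–14; the ring A branch, steps 1–5 then 11–14, is equally long).

## Steps most likely to fail

1. Step 13 (key step). The ester may shift from O6 to O7 before ring closure, which would exchange the lactone and ether oxygens, or intermolecular substitution and ester cleavage may outrun the cyclization. The fallback forms the ether bond first and the lactone last; it sets out from acid 9 and diol 16 and comes back at 21. Acid 9 would be converted with tert-butyl 2,2,2-trichloroacetimidate and catalytic BF3·OEt2 in CH2Cl2 into tert-butyl 2-fluoro-3-formyl-4-methoxy-6-methylbenzoate F1, whose ester cannot be attacked by a phenoxide. Diol 16 with one equivalent of K2CO3 in DMSO at 60–80 °C should ionize at O7 and displace the doubly activated fluoride of F1, giving the diaryl ether tert-butyl 3-formyl-2-[(6-hydroxy-8-methoxy-2,2,5-trimethyl-4-oxochroman-7-yl)oxy]-4-methoxy-6-methylbenzoate F2. TFA in CH2Cl2 should then release the seco acid 3-formyl-2-[(6-hydroxy-8-methoxy-2,2,5-trimethyl-4-oxochroman-7-yl)oxy]-4-methoxy-6-methylbenzoic acid F3. Lactonization of F3 onto its only free hydroxyl (2-chloro-1-methylpyridinium iodide, Et3N, CH2Cl2, reflux, high dilution) should give 21.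

2. Step 9. The ether cleavage may show poor site selectivity, removing the 8-methyl group or both methyl groups. The fallback replaces the selective cleavage by an exhaustive one on an O6-protected substrate; it sets out from 14 and comes back at 17. Pivaloylation of 14 (pivaloyl chloride, Et3N, DMAP, CH2Cl2) should give 7,8-dimethoxy-2,2,5-trimethyl-4-oxochroman-6-yl pivalate F4. BBr3 in CH2Cl2 (−78 → 0 °C) should remove both methyl groups to give 7,8-dihydroxy-2,2,5-trimethyl-4-oxochroman-6-yl pivalate F5, the bulky pivalate being slow to migrate. Alkylation of F5 with 4-methoxybenzyl chloride and KHCO3 in DMF should occur at the more acidic O7 (para to the ketone) to give 8-hydroxy-7-[(4-methoxybenzyl)oxy]-2,2,5-trimethyl-4-oxochroman-6-yl pivalate F6. Methylation (MeI, K2CO3, acetone) should give 8-methoxy-7-[(4-methoxybenzyl)oxy]-2,2,5-trimethyl-4-oxochroman-6-yl pivalate F7, and methanolysis (NaOMe, MeOH, rt) should give 17.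

3. Step 14. The hindered O8 methyl ether may cleave only under conditions forcing enough to open the lactone or ring D. The fallback carries a benzyl ether on O8 so that the last step is a mild debenzylation; it sets out from 14 and comes back at 22.
   - It follows the path above through the pivalate F4 and the diol F5 to the 8-hydroxy compound F6.
   - Benzylation of F6 (BnBr, K2CO3, DMF) should give 8-(benzyloxy)-7-[(4-methoxybenzyl)oxy]-2,2,5-trimethyl-4-oxochroman-6-yl pivalate F8, and methanolysis (NaOMe, MeOH) should give 8-(benzyloxy)-6-hydroxy-7-[(4-methoxybenzyl)oxy]-2,2,5-trimethylchroman-4-one F9.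
   - Acylation of F9 with acid chloride 18 (Et3N, DMAP, CH2Cl2) should give 8-(benzyloxy)-7-[(4-methoxybenzyl)oxy]-2,2,5-trimethyl-4-oxochroman-6-yl 2-fluoro-3-formyl-4-methoxy-6-methylbenzoate F10.
   - TFA with anisole should give 8-(benzyloxy)-7-hydroxy-2,2,5-trimethyl-4-oxochroman-6-yl 2-fluoro-3-formyl-4-methoxy-6-methylbenzoate F11.
   - Cs2CO3 in dilute DMF should close ring C as in step 13 to give the O8-benzyl ring A O-methyl depsidone F12.
   - BCl3 with pentamethylbenzene in CH2Cl2 (−78 → 0 °C) should remove the benzyl group and the formyl-chelated ring A methyl group to give 22.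

## Further compounds

F1 | step 13 | tert-butyl 2-fluoro-3-formyl-4-methoxy-6-methylbenzoate | COc1cc(C)c(C(=O)OC(C)(C)C)c(F)c1C=O
F2 | step 13 | tert-butyl 3-formyl-2-[(6-hydroxy-8-methoxy-2,2,5-trimethyl-4-oxochroman-7-yl)oxy]-4-methoxy-6-methylbenzoate | COc1cc(C)c(C(=O)OC(C)(C)C)c(Oc2c(O)c(C)c3c(c2OC)OC(C)(C)CC3=O)c1C=O
F3 | step 13 | 3-formyl-2-[(6-hydroxy-8-methoxy-2,2,5-trimethyl-4-oxochroman-7-yl)oxy]-4-methoxy-6-methylbenzoic acid | COc1cc(C)c(C(=O)O)c(Oc2c(O)c(C)c3c(c2OC)OC(C)(C)CC3=O)c1C=O
F4 | step 9 | 7,8-dimethoxy-2,2,5-trimethyl-4-oxochroman-6-yl pivalate | COc1c(OC(=O)C(C)(C)C)c(C)c2c(c1OC)OC(C)(C)CC2=O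
F5 | step 9 | 7,8-dihydroxy-2,2,5-trimethyl-4-oxochroman-6-yl pivalate | CC(C)(C)C(=O)Oc1c(C)c2c(c(O)c1O)OC(C)(C)CC2=O
F6 | step 9 | 8-hydroxy-7-[(4-methoxybenzyl)oxy]-2,2,5-trimethyl-4-oxochroman-6-yl pivalate | COc1ccc(COc2c(OC(=O)C(C)(C)C)c(C)c3c(c2O)OC(C)(C)CC3=O)cc1
F7 | step 9 | 8-methoxy-7-[(4-methoxybenzyl)oxy]-2,2,5-trimethyl-4-oxochroman-6-yl pivalate | COc1ccc(COc2c(OC(=O)C(C)(C)C)c(C)c3c(c2OC)OC(C)(C)CC3=O)cc1
F8 | step 14 | 8-(benzyloxy)-7-[(4-methoxybenzyl)oxy]-2,2,5-trimethyl-4-oxochroman-6-yl pivalate | COc1ccc(COc2c(OC(=O)C(C)(C)C)c(C)c3c(c2OCc4ccccc4)OC(C)(C)CC3=O)cc1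
F9 | step 14 | 8-(benzyloxy)-6-hydroxy-7-[(4-methoxybenzyl)oxy]-2,2,5-trimethylchroman-4-one | COc1ccc(COc2c(O)c(C)c3c(c2OCc4ccccc4)OC(C)(C)CC3=O)cc1
F10 | step 14 | 8-(benzyloxy)-7-[(4-methoxybenzyl)oxy]-2,2,5-trimethyl-4-oxochroman-6-yl 2-fluoro-3-formyl-4-methoxy-6-methylbenzoate | COc1ccc(COc2c(OC(=O)c3c(C)cc(OC)c(C=O)c3F)c(C)c3c(c2OCc4ccccc4)OC(C)(C)CC3=O)cc1
F11 | step 14 | 8-(benzyloxy)-7-hydroxy-2,2,5-trimethyl-4-oxochroman-6-yl 2-fluoro-3-formyl-4-methoxy-6-methylbenzoate | COc1cc(C)c(C(=O)Oc2c(C)c3c(c(OCc4ccccc4)c2O)OC(C)(C)CC3=O)c(F)c1C=O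
F12 | step 14 | depsidone with O8-benzyl and ring A O-methyl ethers | Cc1cc(OC)c(C=O)c2c1C(=O)Oc1c(C)c3c(c(OCc4ccccc4)c1O2)OC(C)(C)CC3=O
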